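**Retrosynthetic overview**

1. The last bonds to be made are three O–H bonds (hydrogenolysis of three benzyl ethers) and the N–CH3 bond (reductive methylation after removal of a tert-butanesulfinyl group). That sulfinyl group serves first as chiral auxiliary and then as a non-basic nitrogen protecting group.
2. Key disconnection: ring C (the pyranone) is opened at O1–C2 and C4–C4a. Both bonds are made in one flask from a 4-(piperidin-2-yl)-3,5-bis(benzyloxy)phenol and (E)-4-(benzyloxy)cinnamoyl chloride, by magnesium-templated ortho-C-acylation followed by a thiourea-catalysed enantioselective oxa-Michael closure that sets C2.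
3. Enabling feature: ring A is a 2-substituted phloroglucinol. C6 carries the piperidine, the two ring CH positions meta to C6 (C8 and the future C4a) are equivalent by rotation about the C6–piperidine bond, and only the oxygen para to C6 (the future O1) is free while O5 and O7 are benzylated. Acylation at either CH and closure through the single free OH can therefore give only the 6-substituted flavanone.
4. The arylpiperidine comes from lithiation between the two benzyloxy groups of silyl-protected 3,5-bis(benzyloxy)phenol, addition to the (R)-tert-butanesulfinyl imine of 5-chloropentanal (sets the piperidine centre) and N-alkylative ring closure.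
5. Ring order: ring A (purchased), then the piperidine ring, then ring C.

Key step: step 7

Assumption: the aryl Grignard adds to the N-sulfinyl aldimine through the magnesium-bridged six-membered transition state, so that the (R)-configured sulfur gives the (R)-configured carbon.

**Route**

Step 1
Reactants: 1 3,5-bis(benzyloxy)phenol
Product: 2 [3,5-bis(benzyloxy)phenoxy]tri(propan-2-yl)silane
Conditions: i-Pr3SiCl, imidazole, DMF, rt
Reagents that add atoms: chlorotri(propan-2-yl)silane CC(C)[Si](Cl)(C(C)C)C(C)C
Why: O-silylation of the phenol (silyl ether formation) masks the future O1 with a bulky, non-directing group, so that the later lithiation is steered to the carbon between the two benzyloxy groups.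

Step 2
Reactants: 3 5-chloropentanal; 4 (R)-2-methylpropane-2-sulfinamide
Product: 5 (R)-N-[(1E)-5-chloropentylidene]-2-methylpropane-2-sulfinamide
Conditions: pyrrolidine (10 mol%), 4 Å molecular sieves, CH2Cl2, rt
Reagents that add atoms: none
Why: amine-catalysed condensation of the aldehyde with the sulfinamide (imine formation) should give the (E)-N-sulfinyl aldimine, the sulfur centre coming unchanged from 4.

Step 3
Reactants: 2 [3,5-bis(benzyloxy)phenoxy]tri(propan-2-yl)silane; 5 (R)-N-[(1E)-5-chloropentylidene]-2-methylpropane-2-sulfinamide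
Product: 8 (R)-N-[(1R)-1-{2,6-bis(benzyloxy)-4-[tri(propan-2-yl)silyloxy]phenyl}-5-chloropentyl]-2-methylpropane-2-sulfinamide, via aryllithium 6 (not isolated), via arylmagnesium bromide 7 (not isolated)
Conditions: n-BuLi, Et2O, 0 °C to rt; MgBr2·OEt2, 0 °C; 5, toluene, −78 to −20 °C; then H2O
Reagents that add atoms: none
Why: directed ortho-metalation at the carbon flanked by both benzyloxy groups, lithium-to-magnesium exchange and 1,2-addition of the aryl Grignard reagent to the N-sulfinyl aldimine through the magnesium-bridged six-membered chair transition state should set the (R) carbon centre under control of the (R) sulfur centre.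

Step 4
Reactants: 8 (R)-N-[(1R)-1-{2,6-bis(benzyloxy)-4-[tri(propan-2-yl)silyloxy]phenyl}-5-chloropentyl]-2-methylpropane-2-sulfinamide
Product: 9 (2R)-2-{2,6-bis(benzyloxy)-4-[tri(propan-2-yl)silyloxy]phenyl}-1-[(R)-tert-butylsulfinyl]piperidine
Conditions: KN(SiMe3)2, THF, 0 °C to rt
Reagents that add atoms: none
Why: deprotonation of the sulfinamide N–H and intramolecular N-alkylation by the primary chloride (6-exo-tet SN2 ring closure) should form the piperidine without touching the benzylic centre.

Step 5
Reactants: 9 (2R)-2-{2,6-bis(benzyloxy)-4-[tri(propan-2-yl)silyloxy]phenyl}-1-[(R)-tert-butylsulfinyl]piperidine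
Product: 10 3,5-bis(benzyloxy)-4-{(2R)-1-[(R)-tert-butylsulfinyl]piperidin-2-yl}phenol
Conditions: Bu4NF, AcOH, THF, 0 °C
Reagents that add atoms: none
Why: fluoride-mediated desilylation of the aryl silyl ether should free the single phenol, the sulfinamide and the benzyl ethers being inert to buffered fluoride.

Step 6
Reactants: 11 (2E)-3-[4-(benzyloxy)phenyl]prop-2-enoic acid
Product: 12 (2E)-3-[4-(benzyloxy)phenyl]prop-2-enoyl chloride
Conditions: (COCl)2, DMF (cat.), CH2Cl2, 0 °C to rt; concentrated and used crude
Reagents that add atoms: oxalyl chloride O=C(Cl)C(Cl)=O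
Why: acid chloride formation through chloroiminium (Vilsmeier-type) activation should proceed without affecting the (E)-alkene or the benzyl ether.

Step 7
Reactants: 10 3,5-bis(benzyloxy)-4-{(2R)-1-[(R)-tert-butylsulfinyl]piperidin-2-yl}phenol; 12 (2E)-3-[4-(benzyloxy)phenyl]prop-2-enoyl chloride
Product: 15 (2S)-5,7-bis(benzyloxy)-2-[4-(benzyloxy)phenyl]-6-{(2R)-1-[(R)-tert-butylsulfinyl]piperidin-2-yl}-2,3-dihydro-4H-chromen-4-one, via magnesium phenolate 13 (not isolated), via chalcone 14 (not isolated)
Conditions: EtMgBr (1.05 equiv), toluene, 0 °C; 12 (1.05 equiv), 0 °C to rt; then 1,4-dioxane, 1-[3,5-bis(trifluoromethyl)phenyl]-3-(6'-methoxycinchonan-9-yl)thiourea (15 mol%; 9-epi series, quinidine- or quinine-derived, whichever delivers the (2S) flavanone), −20 °C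
Reagents that add atoms: none
Why: The magnesium phenolate 13 binds the acid chloride and delivers it to the ortho carbon through a six-membered chelate (C4–C4a bond); rearomatisation gives 2'-hydroxychalcone 14, which should stay magnesium-chelated between phenol oxygen and carbonyl in a conformation that cannot ring-close until 1,4-dioxane strips the magnesium halide and the bifunctional thiourea (thiourea N–H to the enone carbonyl, quinuclidine nitrogen to the phenol O–H) mediates conjugate addition of O1 to C2 (O1–C2 bond). The closest known reaction types are the metal-phenolate-templated ortho-acylation of phenols with cinnamoyl chlorides to 2'-hydroxychalcones, the Lewis-acid one-pot cinnamoylation and cyclisation of 3,5-dialkoxyphenols to racemic flavanones, and the cinchona-thiourea-catalysed enantioselective cyclisation of 2'-hydroxychalcones to flavanones. Ring C closes by a 6-endo-trig oxa-Michael addition. The C2 centre is set by the catalyst, which should direct O1 to the Si face of C2 to give (2S) (the two pseudoenantiomers address opposite faces); the existing (R) centre is remote and untouched, and any (2R) epimer is a diastereomer of 15 that chromatography should remove. The step needs C- over O-acylation and 1,2- over conjugate attack on the cinnamoyl unit (magnesium template, aprotic medium without Brønsted acid), a single acylation site (the position para to the free OH is occupied by the piperidine-bearing carbon and the two ortho CH are equivalent by rotation about the aryl–piperidine bond) and closure to the 6- and not the 8-substituted flavanone (O5 and O7 are benzylated, so only the oxygen para to the piperidine-bearing carbon can add). The N-sulfinyl group keeps the nitrogen non-basic and non-nucleophilic, so that neither acylammonium fragmentation of the electron-rich benzylic C–N bond nor amine-mediated uncatalysed closure should compete.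

Step 8
Reactants: 15 (2S)-5,7-bis(benzyloxy)-2-[4-(benzyloxy)phenyl]-6-{(2R)-1-[(R)-tert-butylsulfinyl]piperidin-2-yl}-2,3-dihydro-4H-chromen-4-one
Product: 17 (2S)-5,7-bis(benzyloxy)-2-[4-(benzyloxy)phenyl]-6-[(2R)-1-methylpiperidin-2-yl]-2,3-dihydro-4H-chromen-4-one, via secondary amine 16 (not isolated)
Conditions: HCl (4 M in dioxane), MeOH, 0 °C; concentrated; then aq. HCHO, NaOAc, NaBH(OAc)3, ClCH2CH2Cl, rt
Reagents that add atoms: formaldehyde C=O
Why: acidolysis of the N–S bond should release the piperidine as its hydrochloride, and reductive amination with formaldehyde (iminium reduction by the acetoxyborohydride, which should not reduce the aryl ketone) installs N-methyl under acidic to neutral conditions that leave C2 and the benzylic C–N centre untouched.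

Step 9
Reactants: 17 (2S)-5,7-bis(benzyloxy)-2-[4-(benzyloxy)phenyl]-6-[(2R)-1-methylpiperidin-2-yl]-2,3-dihydro-4H-chromen-4-one
Product: 18 (2S)-5,7-dihydroxy-2-(4-hydroxyphenyl)-6-[(2R)-1-methylpiperidin-2-yl]-2,3-dihydro-4H-chromen-4-one
Conditions: H2 (1 atm), Pd/C (10% Pd), AcOH (2 equiv), EtOAc–MeOH, rt
Reagents that add atoms: none
Why: hydrogenolysis of the three aryl benzyl ethers with the amine protonated (so that it does not slow the catalyst) should free the phenols without any base, so the base-labile C2 centre of the 5-hydroxyflavanone is not epimerised.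

**Compound list**

1 | 3,5-bis(benzyloxy)phenol | Oc1cc(OCc2ccccc2)cc(OCc2ccccc2)c1 | starting material
2 | [3,5-bis(benzyloxy)phenoxy]tri(propan-2-yl)silane | CC(C)[Si](Oc1cc(OCc2ccccc2)cc(OCc2ccccc2)c1)(C(C)C)C(C)C | intermediate
3 | 5-chloropentanal | O=CCCCCCl | starting material
4 | (R)-2-methylpropane-2-sulfinamide | CC(C)(C)[S@@](=O)N | starting material
5 | (R)-N-[(1E)-5-chloropentylidene]-2-methylpropane-2-sulfinamide | CC(C)(C)[S@@](=O)/N=C/CCCCCl | intermediate
6 | {2,6-bis(benzyloxy)-4-[tri(propan-2-yl)silyloxy]phenyl}lithium | [Li]c1c(OCc2ccccc2)cc(O[Si](C(C)C)(C(C)C)C(C)C)cc1OCc1ccccc1 | intermediate (not isolated)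
7 | {2,6-bis(benzyloxy)-4-[tri(propan-2-yl)silyloxy]phenyl}magnesium bromide | Br[Mg]c1c(OCc2ccccc2)cc(O[Si](C(C)C)(C(C)C)C(C)C)cc1OCc1ccccc1 | intermediate (not isolated)
8 | (R)-N-[(1R)-1-{2,6-bis(benzyloxy)-4-[tri(propan-2-yl)silyloxy]phenyl}-5-chloropentyl]-2-methylpropane-2-sulfinamide | CC(C)(C)[S@@](=O)N[C@H](CCCCCl)c1c(OCc2ccccc2)cc(O[Si](C(C)C)(C(C)C)C(C)C)cc1OCc1ccccc1 | intermediate
9 | (2R)-2-{2,6-bis(benzyloxy)-4-[tri(propan-2-yl)silyloxy]phenyl}-1-[(R)-tert-butylsulfinyl]piperidine | CC(C)(C)[S@@](=O)N1CCCC[C@@H]1c1c(OCc2ccccc2)cc(O[Si](C(C)C)(C(C)C)C(C)C)cc1OCc1ccccc1 | intermediate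
10 | 3,5-bis(benzyloxy)-4-{(2R)-1-[(R)-tert-butylsulfinyl]piperidin-2-yl}phenol | CC(C)(C)[S@@](=O)N1CCCC[C@@H]1c1c(OCc2ccccc2)cc(O)cc1OCc1ccccc1 | intermediate
11 | (2E)-3-[4-(benzyloxy)phenyl]prop-2-enoic acid | OC(=O)/C=C/c1ccc(OCc2ccccc2)cc1 | starting material
12 | (2E)-3-[4-(benzyloxy)phenyl]prop-2-enoyl chloride | ClC(=O)/C=C/c1ccc(OCc2ccccc2)cc1 | intermediate
13 | bromomagnesium 3,5-bis(benzyloxy)-4-{(2R)-1-[(R)-tert-butylsulfinyl]piperidin-2-yl}phenolate | CC(C)(C)[S@@](=O)N1CCCC[C@@H]1c1c(OCc2ccccc2)cc(O[Mg]Br)cc1OCc1ccccc1 | intermediate (not isolated)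
14 | (2E)-1-[2,4-bis(benzyloxy)-3-{(2R)-1-[(R)-tert-butylsulfinyl]piperidin-2-yl}-6-hydroxyphenyl]-3-[4-(benzyloxy)phenyl]prop-2-en-1-one | CC(C)(C)[S@@](=O)N1CCCC[C@@H]1c1c(OCc2ccccc2)cc(O)c(C(=O)/C=C/c2ccc(OCc3ccccc3)cc2)c1OCc1ccccc1 | intermediate (not isolated)
15 | (2S)-5,7-bis(benzyloxy)-2-[4-(benzyloxy)phenyl]-6-{(2R)-1-[(R)-tert-butylsulfinyl]piperidin-2-yl}-2,3-dihydro-4H-chromen-4-one | CC(C)(C)[S@@](=O)N1CCCC[C@@H]1c1c(OCc2ccccc2)cc2c(c1OCc1ccccc1)C(=O)C[C@@H](c1ccc(OCc3ccccc3)cc1)O2 | intermediate
16 | (2S)-5,7-bis(benzyloxy)-2-[4-(benzyloxy)phenyl]-6-[(2R)-piperidin-2-yl]-2,3-dihydro-4H-chromen-4-one (formed as its hydrochloride) | N1CCCC[C@@H]1c1c(OCc2ccccc2)cc2c(c1OCc1ccccc1)C(=O)C[C@@H](c1ccc(OCc3ccccc3)cc1)O2 | intermediate (not isolated)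
17 | (2S)-5,7-bis(benzyloxy)-2-[4-(benzyloxy)phenyl]-6-[(2R)-1-methylpiperidin-2-yl]-2,3-dihydro-4H-chromen-4-one | CN1CCCC[C@@H]1c1c(OCc2ccccc2)cc2c(c1OCc1ccccc1)C(=O)C[C@@H](c1ccc(OCc3ccccc3)cc1)O2 | intermediate
18 | (2S)-5,7-dihydroxy-2-(4-hydroxyphenyl)-6-[(2R)-1-methylpiperidin-2-yl]-2,3-dihydro-4H-chromen-4-one | CN1CCCC[C@@H]1c1c(O)cc2c(c1O)C(=O)C[C@@H](c1ccc(O)cc1)O2 | target

**Step count and risks**

Total step count: 9. Longest linear sequence: 7 steps (1 to 2 to 8 to 9 to 10 to 15 to 17 to 18, steps 1, 3, 4, 5, 7, 8 and 9).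

The three steps most likely to fail, most risky first:

First, step 7. The phenolate may be acylated on oxygen instead of carbon. The ring closure may show insufficient facial selectivity, or may start without the catalyst while magnesium salts are still present. Reversible ring opening may also erode C2. The fallback builds ring C in separate known stages and sets C2 by a ligand-controlled carbon–carbon bond formation. It sets out from 10:
- Acetylation (Ac2O, pyridine) gives the aryl acetate F1.
- Photo-Fries rearrangement (254 nm, MeCN; the para position is blocked and the two ortho positions are equivalent) gives the 2-hydroxyacetophenone F2.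
- Condensation with Me2NCH(OMe)2 (toluene, 90 °C) gives the enaminone F3.
- Acid-promoted ring closure with loss of dimethylamine (pyridinium p-toluenesulfonate, toluene, 80 °C) gives the chromone F4.
- Asymmetric conjugate addition of 4-(benzyloxy)phenylboronic acid, catalysed by Pd(OCOCF3)2 with (R)-4-tert-butyl-2-(pyridin-2-yl)-4,5-dihydro-1,3-oxazole (NH4PF6, H2O, ClCH2CH2Cl, 60 °C), should give the (2S) product.

This fallback comes back to the route at 15.

Second, step 3. The enolisable aldimine may be deprotonated by the hindered aryl nucleophile, and facial selectivity in the addition may be poor. The fallback makes the C–N centre by reduction instead of by carbon–carbon bond formation. It sets out from 2: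
- The aryllithium 6 is acylated with 5-chloro-N-methoxy-N-methylpentanamide to give the aryl ketone F5.
- Ti(OEt)4-mediated condensation with 4 gives the N-sulfinyl ketimine F6.
- NaBH4 reduction (THF, −48 °C), through the cyclic transition state in which hydride is delivered from the sulfinyl-oxygen-bound boron, should give the (R) carbon centre.

This fallback comes back to the route at 8.

Third, step 9. Over-reduction may occur (hydrogenolysis of the benzylic C2–O1 bond or reduction of the ketone), or the debenzylation may stall. The fallback removes the benzyl groups without hydrogen. It sets out from 17 and uses BCl3 with pentamethylbenzene as benzyl-cation scavenger (CH2Cl2, −78 °C), which should give 18 directly; it makes no new compound (F0).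

Further compounds

F1 | step 7 | 3,5-bis(benzyloxy)-4-{(2R)-1-[(R)-tert-butylsulfinyl]piperidin-2-yl}phenyl acetate | CC(C)(C)[S@@](=O)N1CCCC[C@@H]1c1c(OCc2ccccc2)cc(OC(C)=O)cc1OCc1ccccc1
F2 | step 7 | 1-[2,4-bis(benzyloxy)-3-{(2R)-1-[(R)-tert-butylsulfinyl]piperidin-2-yl}-6-hydroxyphenyl]ethan-1-one | CC(C)(C)[S@@](=O)N1CCCC[C@@H]1c1c(OCc2ccccc2)cc(O)c(C(C)=O)c1OCc1ccccc1
F3 | step 7 | (2E)-1-[2,4-bis(benzyloxy)-3-{(2R)-1-[(R)-tert-butylsulfinyl]piperidin-2-yl}-6-hydroxyphenyl]-3-(dimethylamino)prop-2-en-1-one | CC(C)(C)[S@@](=O)N1CCCC[C@@H]1c1c(OCc2ccccc2)cc(O)c(C(=O)/C=C/N(C)C)c1OCc1ccccc1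
F4 | step 7 | 5,7-bis(benzyloxy)-6-{(2R)-1-[(R)-tert-butylsulfinyl]piperidin-2-yl}-4H-chromen-4-one | CC(C)(C)[S@@](=O)N1CCCC[C@@H]1c1c(OCc2ccccc2)cc2occc(=O)c2c1OCc1ccccc1
F5 | step 3 | 1-{2,6-bis(benzyloxy)-4-[tri(propan-2-yl)silyloxy]phenyl}-5-chloropentan-1-one | O=C(CCCCCl)c1c(OCc2ccccc2)cc(O[Si](C(C)C)(C(C)C)C(C)C)cc1OCc1ccccc1
F6 | step 3 | (R)-N-[(1E)-1-{2,6-bis(benzyloxy)-4-[tri(propan-2-yl)silyloxy]phenyl}-5-chloropentylidene]-2-methylpropane-2-sulfinamide | CC(C)(C)[S@@](=O)/N=C(\CCCCCl)c1c(OCc2ccccc2)cc(O[Si](C(C)C)(C(C)C)C(C)C)cc1OCc1ccccc1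
F0 | step 9 | none | none
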